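The bond on which everything rests joins the ring A carbonyl carbon to the ring B carbon flanked by CHO and prenyl. In the phloroglucinol pattern of ring B this carbon is a disguised phenol carbon. Ring B is therefore traced back to a 3-prenylphloroglucinaldehyde, and the two rings are first joined through nitrogen as an N-aroylhydrazone. Oxidation with Pb(OAc)4 expels dinitrogen and, in one operation, puts the aroyl carbon on the phenol ipso carbon, breaks the aryl C–O bond and returns the CHO at its final oxidation level. The precursor is the E hydrazone of a MOM-protected ring A benzohydrazide and the prenylated salicylaldehyde, whose only free OH sits between CH=N and prenyl.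

Key step: step 13

Remark: ring A is the halogenated ring and ring B the prenylated ring; MOM cleavage in aqueous methanolic HCl is taken to release the acetal carbon as dimethoxymethane.

Step 1
Reactants: 1 3,5-dimethoxytoluene
Product: 3 methyl 2,6-dimethoxy-4-methylbenzoate, via aryllithium 2 (not isolated)
Conditions: n-BuLi, TMEDA, THF, 0 °C to rt; then added to ClCO2Me (3 equiv), THF, −78 °C
Reagents that add atoms: methyl chloroformate, COC(=O)Cl
Why: Directed ortho-metalation occurs at the ring carbon flanked by both methoxy groups, and aryllithium 2 is C-acylated by excess methyl chloroformate at low temperature, where the doubly ortho-substituted ester resists a second addition.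

Step 2
Reactants: 3 methyl 2,6-dimethoxy-4-methylbenzoate
Product: 5 methyl 2-hydroxy-6-methoxy-4-methylbenzoate, via aryloxydichloroborane 4 (not isolated)
Conditions: BCl3 (1.1 equiv), CH2Cl2, −78 to 0 °C; H2O work-up
Reagents that add atoms: none
Why: Chelation-controlled Lewis acid ether cleavage, in which BCl3 bound to the ester carbonyl removes one ortho methyl group through a six-membered chelate and the boron phenoxide 4 so formed protects the second ether, which desymmetrises ring A.

Step 3
Reactants: 5 methyl 2-hydroxy-6-methoxy-4-methylbenzoate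
Product: 6 methyl 3-bromo-2-hydroxy-6-methoxy-4-methylbenzoate
Conditions: NBS (1.0 equiv), i-Pr2NH (10 mol %), CH2Cl2, 0 °C to rt
Reagents that add atoms: N-bromosuccinimide, O=C1CCC(=O)N1Br
Why: Amine-mediated electrophilic bromination, in which the N-bromoamine formed from NBS and i-Pr2NH is hydrogen-bonded to the phenol and should deliver bromine to the ortho carbon (also para to OMe), with one equivalent at low temperature guarding against dibromination.

Step 4
Reactants: 6 methyl 3-bromo-2-hydroxy-6-methoxy-4-methylbenzoate
Product: 7 methyl 3-bromo-5-chloro-2-hydroxy-6-methoxy-4-methylbenzoate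
Conditions: SO2Cl2 (1.1 equiv), CH2Cl2, 0 °C to rt, dark
Reagents that add atoms: sulfuryl chloride, O=S(=O)(Cl)Cl
Why: Electrophilic aromatic chlorination has a single ring C–H left to attack, para to the phenol and ortho to the methoxy group, so only one ring-chlorinated product can arise, and exclusion of light avoids radical chlorination of the benzylic methyl.

Step 5
Reactants: 7 methyl 3-bromo-5-chloro-2-hydroxy-6-methoxy-4-methylbenzoate
Product: 8 methyl 3-bromo-5-chloro-6-methoxy-2-(methoxymethoxy)-4-methylbenzoate
Conditions: NaH, MOMCl, THF/DMF, 0 °C to rt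
Reagents that add atoms: chloromethyl methyl ether, COCCl
Why: Williamson-type O-alkylation of the preformed sodium phenoxide overcomes the hydrogen bond to the ester and the flanking bromine, and the resulting acetal is stable to all later basic and oxidative steps.

Step 6
Reactants: 8 methyl 3-bromo-5-chloro-6-methoxy-2-(methoxymethoxy)-4-methylbenzoate
Product: 9 3-bromo-5-chloro-6-methoxy-2-(methoxymethoxy)-4-methylbenzoic acid
Conditions: KOSiMe3 (3 equiv), THF, 65 °C; then 0.5 M HCl to pH 4, 0 °C
Reagents that add atoms: none
Why: The carbonyl is shielded by two ortho substituents, so the silanolate is expected to cleave the ester by SN2 attack at the O-methyl carbon (anhydrous nucleophilic ester dealkylation), which leaves the MOM ether, the aryl ether and the aryl halides alone, and acidification only to pH 4 protects the acetal.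

Step 7
Reactants: 9 3-bromo-5-chloro-6-methoxy-2-(methoxymethoxy)-4-methylbenzoic acid
Product: 11 3-bromo-5-chloro-6-methoxy-2-(methoxymethoxy)-4-methylbenzohydrazide, via acyl imidazolide 10 (not isolated)
Conditions: CDI, THF, rt to 50 °C; then N2H4·H2O (5 equiv), 0 °C to rt
Reagents that add atoms: hydrazine (used as hydrate), NN
Why: Nucleophilic acyl substitution through an activated amide, in which CDI converts the hindered acid into acyl imidazolide 10 under neutral conditions that spare the MOM group and a large excess of the small alpha-effect nucleophile hydrazine gives the monoacyl hydrazide without diacylation.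

Step 8
Reactants: 12 2,4,6-trihydroxybenzaldehyde
Product: 13 2-hydroxy-4,6-bis(methoxymethoxy)benzaldehyde
Conditions: MOMCl (2.2 equiv), i-Pr2NEt, CH2Cl2, 0 °C
Reagents that add atoms: chloromethyl methyl ether, COCCl
Why: Selective phenol alkylation, in which the two hydroxyls not bound to the aldehyde are alkylated with an amine base while the chelated ortho OH is left free for the next step.

Step 9
Reactants: 13 2-hydroxy-4,6-bis(methoxymethoxy)benzaldehyde; 14 2-methylbut-3-yn-2-ol
Product: 16 2,4-bis(methoxymethoxy)-6-[(2-methylbut-3-yn-2-yl)oxy]benzaldehyde, via propargylic trifluoroacetate 15 (not isolated)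
Conditions: 14, (CF3CO)2O, DBU, MeCN, −5 °C; then 13, DBU, CuCl2·2H2O (1 mol %), MeCN, 0 °C to rt
Reagents that add atoms: none
Why: Copper-catalysed propargylic etherification, in which trifluoroacetate 15 ionises through a copper acetylide (allenylidene-type) intermediate and the DBU phenoxide of the only free OH attacks the tertiary carbon, a path open where SN2 alkylation with a tertiary halide is not.

Step 10
Reactants: 16 2,4-bis(methoxymethoxy)-6-[(2-methylbut-3-yn-2-yl)oxy]benzaldehyde
Product: 17 2,4-bis(methoxymethoxy)-6-[(2-methylbut-3-en-2-yl)oxy]benzaldehyde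
Conditions: H2 (1 atm), Pd/CaCO3 poisoned with Pb(OAc)2 (Lindlar catalyst), quinoline, EtOAc, rt
Reagents that add atoms: none
Why: Lindlar semihydrogenation reduces the terminal alkyne to the vinyl group and stops there, the poisoned palladium leaving the aryl aldehyde, the acetals and the tertiary aryl ether untouched.

Step 11
Reactants: 17 2,4-bis(methoxymethoxy)-6-[(2-methylbut-3-en-2-yl)oxy]benzaldehyde
Product: 19 2-hydroxy-4,6-bis(methoxymethoxy)-3-(3-methylbut-2-en-1-yl)benzaldehyde, via ortho dienone 18 (not isolated)
Conditions: PhNEt2, 120 °C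
Reagents that add atoms: none
Why: Aromatic Claisen rearrangement, a [3,3] shift to the only unsubstituted ortho carbon (the other bears the CHO), inverts the allyl unit to the prenyl group, dienone 18 tautomerises to the phenol that is again hydrogen-bonded to the aldehyde, and the basic solvent suppresses acid-catalysed chroman formation.

Step 12
Reactants: 11 3-bromo-5-chloro-6-methoxy-2-(methoxymethoxy)-4-methylbenzohydrazide; 19 2-hydroxy-4,6-bis(methoxymethoxy)-3-(3-methylbut-2-en-1-yl)benzaldehyde
Product: 20 (E)-N-aroylhydrazone of 19 with 11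
Conditions: EtOH, AcOH (cat.), 50 °C
Reagents that add atoms: none
Why: Condensation of an acyl hydrazide with an aldehyde gives the N-acylhydrazone, the E geometry being the thermodynamic one and reinforced by the O–H···N hydrogen bond from the ortho phenol.

Step 13
Reactants: 20 (E)-N-aroylhydrazone of 19 with 11
Product: 24 2-[3-bromo-5-chloro-6-methoxy-2-(methoxymethoxy)-4-methylbenzoyl]-4,6-bis(methoxymethoxy)-3-(3-methylbut-2-en-1-yl)benzaldehyde (tris-MOM pestalone G), via azoacetate 21 (not isolated), via bridged oxadiazoline 22 (not isolated), via carbonyl ylide 23 (not isolated)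
Conditions: Pb(OAc)4 (1.1 equiv), THF, 0 °C to rt
Reagents that add atoms: none
Why: Pb(OAc)4 (tetravalent lead) oxidises the hydrazone N–H to azoacetate 21; its acyl oxygen displaces acetate at the former aldehyde carbon (5-exo-tet closure of the 1,3,4-oxadiazoline ring) and the free ring B phenol oxygen caps the acyl carbon (6-endo-trig closure of the fused 1,3-dioxin ring), giving bridged oxadiazoline 22. Cycloreversion expels N2 and leaves carbonyl ylide 23, whose acyl-derived carbon bonds to the neighbouring ipso carbon of ring B through a five-membered isobenzofuran-type array while the aryl C–O bond breaks, so that collapse releases the diaryl ketone and the CHO and no ring stays closed. The closest known reaction type is the lead tetraacetate oxidation of N-acylhydrazones of salicylaldehydes and o-hydroxyaryl ketones to 2-acylbenzaldehydes and 1,2-diacylbenzenes, here applied to a more crowded member of the same substrate class. No stereocentre is created in the product; the sp3 centres of 21 and 22 are transient and the E hydrazone geometry is erased. The step needs site selectivity between the two oxygens ortho to the CHO, which is secured because only the oxygen between CHO and prenyl is a free phenol while the other ring B oxygens and the ring A phenol are MOM ethers. It also needs chemoselectivity over the prenyl alkene and over aromatisation to a 1,3,4-oxadiazole, which should follow from the much faster oxidation of the N–H at 0 °C with a slight excess of oxidant and from the intramolecular trapping of the cyclised cation by the ortho phenol.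

Step 14
Reactants: 24 tris-MOM pestalone G
Product: 25 pestalone G, 2-(3-bromo-5-chloro-2-hydroxy-6-methoxy-4-methylbenzoyl)-4,6-dihydroxy-3-(3-methylbut-2-en-1-yl)benzaldehyde
Conditions: 3 M aq. HCl, MeOH, rt
Reagents that add atoms: none
Why: Acid-catalysed acetal cleavage (transacetalisation to methanol) should remove all three MOM groups at room temperature, mild enough that the prenyl alkene does not cyclise onto the neighbouring phenol and the keto aldehyde is kept.

Compound list
1 | 3,5-dimethoxytoluene | COc1cc(C)cc(OC)c1 | starting material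
2 | (2,6-dimethoxy-4-methylphenyl)lithium | [Li]c1c(OC)cc(C)cc1OC | intermediate
3 | methyl 2,6-dimethoxy-4-methylbenzoate | COC(=O)c1c(OC)cc(C)cc1OC | intermediate
4 | methyl 2-[(dichloroboranyl)oxy]-6-methoxy-4-methylbenzoate | COC(=O)c1c(OB(Cl)Cl)cc(C)cc1OC | intermediate
5 | methyl 2-hydroxy-6-methoxy-4-methylbenzoate | COC(=O)c1c(O)cc(C)cc1OC | intermediate
6 | methyl 3-bromo-2-hydroxy-6-methoxy-4-methylbenzoate | COC(=O)c1c(O)c(Br)c(C)cc1OC | intermediate
7 | methyl 3-bromo-5-chloro-2-hydroxy-6-methoxy-4-methylbenzoate | COC(=O)c1c(O)c(Br)c(C)c(Cl)c1OC | intermediate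
8 | methyl 3-bromo-5-chloro-6-methoxy-2-(methoxymethoxy)-4-methylbenzoate | COC(=O)c1c(OCOC)c(Br)c(C)c(Cl)c1OC | intermediate
9 | 3-bromo-5-chloro-6-methoxy-2-(methoxymethoxy)-4-methylbenzoic acid | OC(=O)c1c(OCOC)c(Br)c(C)c(Cl)c1OC | intermediate
10 | [3-bromo-5-chloro-6-methoxy-2-(methoxymethoxy)-4-methylphenyl](1H-imidazol-1-yl)methanone | O=C(n1ccnc1)c1c(OCOC)c(Br)c(C)c(Cl)c1OC | intermediate
11 | 3-bromo-5-chloro-6-methoxy-2-(methoxymethoxy)-4-methylbenzohydrazide | NNC(=O)c1c(OCOC)c(Br)c(C)c(Cl)c1OC | intermediate
12 | 2,4,6-trihydroxybenzaldehyde | O=Cc1c(O)cc(O)cc1O | starting material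
13 | 2-hydroxy-4,6-bis(methoxymethoxy)benzaldehyde | O=Cc1c(O)cc(OCOC)cc1OCOC | intermediate
14 | 2-methylbut-3-yn-2-ol | CC(C)(O)C#C | starting material
15 | 2-methylbut-3-yn-2-yl trifluoroacetate | CC(C)(OC(=O)C(F)(F)F)C#C | intermediate
16 | 2,4-bis(methoxymethoxy)-6-[(2-methylbut-3-yn-2-yl)oxy]benzaldehyde | O=Cc1c(OC(C)(C)C#C)cc(OCOC)cc1OCOC | intermediate
17 | 2,4-bis(methoxymethoxy)-6-[(2-methylbut-3-en-2-yl)oxy]benzaldehyde | O=Cc1c(OC(C)(C)C=C)cc(OCOC)cc1OCOC | intermediate
18 | 2-formyl-3,5-bis(methoxymethoxy)-6-(3-methylbut-2-en-1-yl)cyclohexa-2,4-dien-1-one | O=CC1=C(OCOC)C=C(OCOC)C(CC=C(C)C)C1=O | intermediate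
19 | 2-hydroxy-4,6-bis(methoxymethoxy)-3-(3-methylbut-2-en-1-yl)benzaldehyde | O=Cc1c(O)c(CC=C(C)C)c(OCOC)cc1OCOC | intermediate
20 | 3-bromo-5-chloro-N'-{(E)-[2-hydroxy-4,6-bis(methoxymethoxy)-3-(3-methylbut-2-en-1-yl)phenyl]methylidene}-6-methoxy-2-(methoxymethoxy)-4-methylbenzohydrazide | COCOc1cc(OCOC)c(CC=C(C)C)c(O)c1/C=N/NC(=O)c1c(OCOC)c(Br)c(C)c(Cl)c1OC | intermediate
21 | azoacetate: acetoxy(aryl)methyl aroyl diazene from 20, ArB–CH(OAc)–N=N–C(=O)–ArA | COCOc1cc(OCOC)c(CC=C(C)C)c(O)c1C(OC(C)=O)N=NC(=O)c1c(OCOC)c(Br)c(C)c(Cl)c1OC | intermediate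
22 | bridged 1,3,4-oxadiazoline: 4H-1,3-benzodioxin of ring B with an N=N bridge from C2 (bearing the ring A aryl) to C4 | COCOc1cc(OCOC)c(CC=C(C)C)c2OC3(c4c(OCOC)c(Br)c(C)c(Cl)c4OC)N=NC(O3)c12 | intermediate
23 | cyclic carbonyl ylide: 2-(ring A aryl)-1,3-benzodioxin-3-ium-4-ide of ring B | COCOc1cc(OCOC)c(CC=C(C)C)c2OC(c3c(OCOC)c(Br)c(C)c(Cl)c3OC)=[O+][CH-]c12 | intermediate
24 | 2-[3-bromo-5-chloro-6-methoxy-2-(methoxymethoxy)-4-methylbenzoyl]-4,6-bis(methoxymethoxy)-3-(3-methylbut-2-en-1-yl)benzaldehyde | COCOc1cc(OCOC)c(CC=C(C)C)c(C(=O)c2c(OCOC)c(Br)c(C)c(Cl)c2OC)c1C=O | intermediate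
25 | pestalone G, 2-(3-bromo-5-chloro-2-hydroxy-6-methoxy-4-methylbenzoyl)-4,6-dihydroxy-3-(3-methylbut-2-en-1-yl)benzaldehyde | COc1c(Cl)c(C)c(Br)c(O)c1C(=O)c1c(C=O)c(O)cc(O)c1CC=C(C)C | target

Total step count: 14. Longest linear sequence: 10 steps (steps 1 to 7, then 12, 13 and 14); the ring B branch contributes steps 8 to 11.

Steps most likely to fail

Step 13. The azoacetate may aromatise to a 2,5-diaryl-1,3,4-oxadiazole faster than the phenol oxygen reaches the doubly ortho-substituted acyl carbon. The oxidant may also attack the prenyl alkene or the electron-rich phenol ring. The fallback forms the ketone by known aryllithium addition and oxidation; it sets out from 8 and 19 and rejoins the route at 24. Ester 8 would be reduced with i-Bu2AlH (CH2Cl2, −78 °C) to [3-bromo-5-chloro-6-methoxy-2-(methoxymethoxy)-4-methylphenyl]methanol F1 and oxidised with MnO2 to 3-bromo-5-chloro-6-methoxy-2-(methoxymethoxy)-4-methylbenzaldehyde F2. Phenol 19 would be converted with Tf2O and pyridine into 2-formyl-3,5-bis(methoxymethoxy)-6-(3-methylbut-2-en-1-yl)phenyl trifluoromethanesulfonate F3. Stannylation (Me3SnSnMe3, Pd(PPh3)4, LiCl, dioxane, 90 °C) would give 4,6-bis(methoxymethoxy)-3-(3-methylbut-2-en-1-yl)-2-(trimethylstannyl)benzaldehyde F4, and NaBH4 in MeOH would reduce it to [4,6-bis(methoxymethoxy)-3-(3-methylbut-2-en-1-yl)-2-(trimethylstannyl)phenyl]methanol F5. Tin–lithium exchange of F5 with MeLi (2 equiv, THF, −78 °C) and addition of the resulting aryllithium alkoxide to F2 would give [3-bromo-5-chloro-6-methoxy-2-(methoxymethoxy)-4-methylphenyl][2-(hydroxymethyl)-3,5-bis(methoxymethoxy)-6-(3-methylbut-2-en-1-yl)phenyl]methanol F6. A double Swern oxidation ((COCl)2, DMSO, Et3N, −78 °C), chosen to avoid lactol over-oxidation to a phthalide, would then deliver 24.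

Step 9. The phenoxide of 13 is hydrogen-bonded to and flanked by the aldehyde, so O-alkylation at the tertiary propargylic carbon may be too slow and the activated ester may be lost to elimination or alkyne coupling. The fallback sets out from 13 and returns at 17, bypassing 16 and the semihydrogenation. It is a Tsuji–Trost O-allylation with purchasable tert-butyl 2-methylbut-3-en-2-yl carbonate and Pd(PPh3)4 in THF at 0 °C, where the phenoxide attacks the more substituted terminus of the 1,1-dimethyl π-allyl palladium complex to give the tertiary ether directly. No new compound is made on the way.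

Step 3. Bromination may occur para to the phenol (next to OMe) or twice, which would put the halogens in the wrong pattern. The fallback sets out from 3 and returns at 6. The symmetric diether 3 would be monobrominated (NBS, MeCN, rt) to methyl 3-bromo-2,6-dimethoxy-4-methylbenzoate F7, a single isomer by symmetry. Chelation-controlled BCl3 demethylation is then expected to take the methoxy group flanked by bromine and the ester, which is twisted out of the ring plane and is the more Lewis-basic, giving 6 with the OH next to bromine.

Further compounds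
F1 | step 13 | [3-bromo-5-chloro-6-methoxy-2-(methoxymethoxy)-4-methylphenyl]methanol | OCc1c(OCOC)c(Br)c(C)c(Cl)c1OC
F2 | step 13 | 3-bromo-5-chloro-6-methoxy-2-(methoxymethoxy)-4-methylbenzaldehyde | O=Cc1c(OCOC)c(Br)c(C)c(Cl)c1OC
F3 | step 13 | 2-formyl-3,5-bis(methoxymethoxy)-6-(3-methylbut-2-en-1-yl)phenyl trifluoromethanesulfonate | O=Cc1c(OS(=O)(=O)C(F)(F)F)c(CC=C(C)C)c(OCOC)cc1OCOC
F4 | step 13 | 4,6-bis(methoxymethoxy)-3-(3-methylbut-2-en-1-yl)-2-(trimethylstannyl)benzaldehyde | O=Cc1c([Sn](C)(C)C)c(CC=C(C)C)c(OCOC)cc1OCOC
F5 | step 13 | [4,6-bis(methoxymethoxy)-3-(3-methylbut-2-en-1-yl)-2-(trimethylstannyl)phenyl]methanol | OCc1c([Sn](C)(C)C)c(CC=C(C)C)c(OCOC)cc1OCOC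
F6 | step 13 | [3-bromo-5-chloro-6-methoxy-2-(methoxymethoxy)-4-methylphenyl][2-(hydroxymethyl)-3,5-bis(methoxymethoxy)-6-(3-methylbut-2-en-1-yl)phenyl]methanol | OCc1c(C(O)c2c(OCOC)c(Br)c(C)c(Cl)c2OC)c(CC=C(C)C)c(OCOC)cc1OCOC
F0 | step 9 | none | none
F7 | step 3 | methyl 3-bromo-2,6-dimethoxy-4-methylbenzoate | COC(=O)c1c(OC)c(Br)c(C)cc1OC
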